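**Plan** (coumarin numbering for the bicycle; side chain C1'–C8' counted from the ether carbon)

- Feature used: the benzene ring (C4a, C5, C6, C7, C8, C8a) carries three neighbouring, different oxygens (C7 ether, C8 methoxy, C8a lactone oxygen) beside the carbon-bearing C4a; a 1,1,2,3-tetraoxygenated butadiene and an ynal assemble exactly this in one cycloaddition–aromatisation.
- Cuts on the core, in retrosynthetic order: the acetonide on the C5'/C6' diol; O1–C2 and C3=C4 of the pyranone (a two-carbon ketene unit); C5–C6 and C4a–C8a of the benzene ring (diene + propynal); the vinylic C7–O bond (side-chain alkoxide + enol tosylate).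
- Cuts on the side chain: C3'–CH3 (cuprate), C3'–C4' (acetylide + triflate), C7'=C8' (Wittig) and C7'–CH3 (Grignard), back to the four carbons C4'–C7' of tartrate.
- Forward order: tartrate gives C4'–C7', a propargyl unit adds C1'–C3', the (E)-alkene is set, the chain oxygen is joined to the acetoacetate unit and the diene is made; the benzene ring arises first (step 16), the pyranone second (step 17), the diol is freed last.
- Stereochemistry: C5' and C6' are the two carbinol carbons of diethyl L-tartrate, held in a trans-dioxolane and never broken; the (2'E)-alkene comes from anti hydroalumination–iodination of an alkynol and methylation with retention.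

Key step: step 16

Shorthand: Dx = (4S,5S)-2,2-dimethyl-5-(prop-1-en-2-yl)-1,3-dioxolan-4-yl; SC = (2E)-4-Dx-3-methylbut-2-en-1-yl, the protected side chain bonded through C1'.

Assumption: the enol tosylate, the β-alkoxy enoate and the silyl ketene acetal diene are used as mixtures of double-bond isomers (that bond is left undefined in their SMILES) and the keto ester as the racemate, because these elements vanish when the ring becomes aromatic.

**Step 1**
Reactants: 1 diethyl L-tartrate
Product: 2 diethyl (4R,5R)-2,2-dimethyl-1,3-dioxolane-4,5-dicarboxylate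
Conditions: Me2C(OMe)2, p-TsOH·H2O (cat.), cyclohexane, reflux, MeOH distilled off
Reagents that add atoms: 2,2-dimethoxypropane, COC(C)(C)OC
Why: Acid-catalysed acetal exchange closes the trans-dioxolane on the threo diol without touching either stereocentre, so C5' and C6' are fixed here by the chiral pool.

**Step 2**
Reactants: 2 diethyl (4R,5R)-2,2-dimethyl-1,3-dioxolane-4,5-dicarboxylate
Product: 3 (4R,5R)-N4,N5-dimethoxy-N4,N5,2,2-tetramethyl-1,3-dioxolane-4,5-dicarboxamide
Conditions: MeNH(OMe)·HCl, i-PrMgCl, THF, −20 → 0 °C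
Reagents that add atoms: N,O-dimethylhydroxylamine hydrochloride, CNOC.Cl
Why: The chloromagnesium amide made in the flask aminolyses both esters (ester to N-methoxy-N-methylamide exchange) at a temperature at which the α-alkoxy centres of the trans-dioxolane should not epimerise.

**Step 3**
Reactants: 3 (4R,5R)-N4,N5-dimethoxy-N4,N5,2,2-tetramethyl-1,3-dioxolane-4,5-dicarboxamide
Product: 4 (4R,5R)-5-acetyl-N-methoxy-N,2,2-trimethyl-1,3-dioxolane-4-carboxamide
Conditions: MeMgBr (1.2 equiv), THF, −15 °C
Reagents that add atoms: methylmagnesium bromide, C[Mg]Br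
Why: In this Weinreb ketone synthesis the first addition gives a stable magnesium chelate, and C2-symmetric bis-amides of the tartrate series are known to take up only one Grignard equivalent under such control, which tells the two ends of the four-carbon unit apart.

**Step 4**
Reactants: 4 (4R,5R)-5-acetyl-N-methoxy-N,2,2-trimethyl-1,3-dioxolane-4-carboxamide
Product: 5 (4R,5S)-N-methoxy-N,2,2-trimethyl-5-(prop-1-en-2-yl)-1,3-dioxolane-4-carboxamide
Conditions: Ph3PCH3Br, KOt-Bu, THF, 0 °C → rt
Reagents that add atoms: methyltriphenylphosphonium bromide, C[P+](c1ccccc1)(c1ccccc1)c1ccccc1.[Br-]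
Why: Wittig methylenation of the methyl ketone installs C7'=C8', the amide being inert to the ylide and the trans-dioxolane being the more stable arrangement should the α-centre enolise.

**Step 5**
Reactants: 5 (4R,5S)-N-methoxy-N,2,2-trimethyl-5-(prop-1-en-2-yl)-1,3-dioxolane-4-carboxamide
Product: 7 Dx-methanol, via aldehyde 6 (not isolated)
Conditions: NaBH4, MeOH, 0 °C → rt
Reagents that add atoms: none
Why: α-Alkoxy N-methoxy-N-methylamides are electrophilic enough for hydride reduction by NaBH4 in methanol through the aldehyde to the primary alcohol, while alkene and acetal are inert.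

**Step 6**
Reactants: 7 Dx-methanol
Product: 8 Dx-methyl trifluoromethanesulfonate
Conditions: Tf2O, pyridine, CH2Cl2, −78 → −30 °C; cold aqueous work-up, used at once
Reagents that add atoms: trifluoromethanesulfonic anhydride, O=S(=O)(OS(=O)(=O)C(F)(F)F)C(F)(F)F
Why: O-Sulfonylation gives the primary triflate, the leaving group needed because the β-oxygen of the dioxolane makes halides and tosylates at this carbon too slow in SN2 reactions.

**Step 7**
Reactants: 8 Dx-methyl trifluoromethanesulfonate; 9 tert-butyldimethyl(prop-2-yn-1-yloxy)silane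
Product: 11 tert-butyl[(4-Dx-but-2-yn-1-yl)oxy]dimethylsilane, via lithium acetylide 10 (not isolated)
Conditions: 9, n-BuLi, THF, −78 °C; then 8, DMPU, −78 → −20 °C
Reagents that add atoms: none
Why: SN2 alkylation of a lithium acetylide by a primary triflate in THF–DMPU forms the C3'–C4' bond and brings in C1'–C3' without touching the stereocentres.

**Step 8**
Reactants: 11 tert-butyl[(4-Dx-but-2-yn-1-yl)oxy]dimethylsilane
Product: 12 4-Dx-but-2-yn-1-ol
Conditions: Bu4NF, THF, 0 °C → rt
Reagents that add atoms: none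
Why: Fluoride cleaves the primary silyl ether (desilylation driven by the Si–F bond), leaves the acetonide and frees the hydroxyl that directs the next step.

**Step 9**
Reactants: 12 4-Dx-but-2-yn-1-ol
Product: 14 (2Z)-4-Dx-3-iodobut-2-en-1-ol, via vinylalanate 13 (not isolated)
Conditions: NaAlH2(OCH2CH2OMe)2, THF, 0 °C → rt; then I2, THF, −78 → 0 °C
Reagents that add atoms: iodine, II
Why: Hydroxyl-directed anti hydroalumination puts hydride on C2' and aluminium on C3' in a five-membered alanate, and iodinolysis of the C–Al bond with retention gives the (Z)-3-iodo allylic alcohol, so the trans addition sets the alkene geometry.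

**Step 10**
Reactants: 14 (2Z)-4-Dx-3-iodobut-2-en-1-ol
Product: 15 (2E)-4-Dx-3-methylbut-2-en-1-ol (SC-OH)
Conditions: Me2CuLi (from MeLi and CuI, excess), Et2O, 0 °C
Reagents that add atoms: lithium dimethylcuprate (from MeLi and CuI), [Li+].C[Cu-]C
Why: Cross-coupling of the alkenyl iodide with the cuprate replaces iodine by methyl with retention of configuration, which places C4' trans to C1' and gives the (E)-trisubstituted alkene of the target.

**Step 11**
Reactants: 16 methyl methoxyacetate
Product: 18 methyl 2-methoxy-3-oxobutanoate, via lithium enolate 17 (not isolated)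
Conditions: LiN(i-Pr)2, THF, −78 °C; then MeC(O)N(OMe)Me, −78 → 0 °C
Reagents that add atoms: N-methoxy-N-methylacetamide, CC(=O)N(C)OC
Why: C-Acylation of the ester enolate by an N-methoxy-N-methylamide (crossed Claisen-type condensation) rests at the tetrahedral lithium chelate until work-up, which avoids O-acylation and a second addition.

**Step 12**
Reactants: 18 methyl 2-methoxy-3-oxobutanoate
Product: 19 methyl 2-methoxy-3-(tosyloxy)but-2-enoate
Conditions: TsCl, N-methylimidazole, Et3N, MeCN, 0 °C
Reagents that add atoms: p-toluenesulfonyl chloride, Cc1ccc(cc1)S(=O)(=O)Cl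
Why: O-Sulfonylation of the β-keto ester enolate by the N-sulfonylimidazolium salt gives the enol tosylate, a vinylogous mixed anhydride activated for substitution at its β-carbon.

**Step 13**
Reactants: 15 (2E)-4-Dx-3-methylbut-2-en-1-ol; 19 methyl 2-methoxy-3-(tosyloxy)but-2-enoate
Product: 21 methyl 2-methoxy-3-(SC-oxy)but-2-enoate, via sodium alkoxide 20 (not isolated)
Conditions: NaH, THF, 0 °C; then 19, −20 °C → rt
Reagents that add atoms: none
Why: Nucleophilic vinylic substitution by addition–elimination, in which the alkoxide adds to the β-carbon of the enoate and tosylate leaves, forms the future C7–O bond with the whole side chain in place.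

**Step 14**
Reactants: 21 methyl 2-methoxy-3-(SC-oxy)but-2-enoate
Product: 23 [1,2-dimethoxy-3-(SC-oxy)buta-1,3-dien-1-yl]oxy-trimethylsilane, via lithium dienolate 22 (not isolated)
Conditions: Me3SiCl, LiN(i-Pr)2, THF, −78 °C (silyl chloride present from the start); pentane, filtration under argon, used crude
Reagents that add atoms: chlorotrimethylsilane, C[Si](C)(C)Cl
Why: Kinetic γ-deprotonation of the β-alkoxy enoate gives the extended enolate, which is O-silylated as it forms (the usual entry to 1-alkoxy-1-silyloxy-3-alkoxybutadienes from 3-alkoxycrotonates) before it can undergo a [3,3] shift.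

**Step 15**
Reactants: 24 propargyl alcohol
Product: 25 propynal
Conditions: CrO3, H2SO4, H2O, 5–10 °C, about 50 mbar, product collected at −78 °C
Reagents that add atoms: none
Why: Chromic acid oxidation of the primary propargylic alcohol stops at the aldehyde because the volatile ynal is swept out of the aqueous oxidant under reduced pressure as it forms.

**Step 16**
Reactants: 23 [1,2-dimethoxy-3-(SC-oxy)buta-1,3-dien-1-yl]oxy-trimethylsilane; 25 propynal
Product: 28 2-hydroxy-3-methoxy-4-(SC-oxy)benzaldehyde, via cycloadduct 26 (not isolated), via aryl silyl ether 27 (not isolated)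
Conditions: 25 (1.5 equiv), toluene, −40 °C → rt; then 5% aq. citric acid, THF, 0 °C
Reagents that add atoms: none
Why: The donor-rich vinylketene acetal 23 and the ynal 25 join in a [4+2] cycloaddition whose two bonds form in one step but to unequal extent in the transition state, the CH2 terminus of the diene (future C6) bonding ahead to the β-carbon of propynal (future C5) and the acetal carbon (future C8a) to the formyl-bearing carbon (future C4a), after which the 1,4-cyclohexadiene 26 expels methanol from its mixed acetal and the aryl silyl ether 27 is hydrolysed on acidic work-up. The closest known reaction type is the cycloaddition–aromatisation of silyl ketene acetal dienes (1-alkoxy-1-silyloxy-1,3-dienes with a 3-oxygen) with alkynyl esters, ketones and aldehydes, in which an alcohol is lost. The benzene ring (C4a, C5, C6, C7, C8, C8a) is closed by this intermolecular cycloaddition, its new bonds C5–C6 and C4a–C8a arising in the same event, and the carbocycle turns aromatic in the same flask. No stereocentre is created, since the acetal carbon of 26 ends as an sp2 ring atom and C5' and C6' lie far from the reacting atoms. Two selectivities are needed: the formyl group must end beside the C8a oxygen, which follows from the polarisation of the diene by its oxygens at C7 and C8a (largest HOMO coefficient at CH2) matched to the ynal (largest LUMO coefficient at the β-carbon), and the cycloaddition must outrun the [3,3] sigmatropic shift of the O-allyl enol ether, which should be slow below room temperature because its allyl terminus C3' would have to become quaternary, whereas the ynal reacts readily.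

**Step 17**
Reactants: 28 2-hydroxy-3-methoxy-4-(SC-oxy)benzaldehyde; 29 ketenylidenetriphenylphosphorane
Product: 31 8-methoxy-7-(SC-oxy)-2H-chromen-2-one, via ester ylide 30 (not isolated)
Conditions: toluene, 110 °C
Reagents that add atoms: none
Why: The phenol adds across the ketene C=C bond of the cumulated ylide to give the aryl (triphenylphosphoranylidene)acetate, whose stabilised ylide closes the pyranone by intramolecular Wittig reaction with the ortho formyl group, a ring closure that can only give the cis C3=C4 bond.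

**Step 18**
Reactants: 31 8-methoxy-7-(SC-oxy)-2H-chromen-2-one
Product: 32 7-{[(2E,5S,6S)-5,6-dihydroxy-3,7-dimethylocta-2,7-dien-1-yl]oxy}-8-methoxy-2H-chromen-2-one
Conditions: AcOH–H2O (4:1), 40 °C
Reagents that add atoms: none
Why: Mild aqueous acid hydrolyses the dioxolane at its acetal carbon, so the C–O bonds at C5' and C6' are not broken, and the lactone and the allylic aryl ether should survive acid of this strength, as such ethers do in the dilute-acid hydration of side-chain epoxides in this coumarin family.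

**Compound list**

1 | diethyl L-tartrate, diethyl (2R,3R)-2,3-dihydroxybutanedioate | CCOC(=O)[C@H](O)[C@@H](O)C(=O)OCC | starting material
2 | diethyl (4R,5R)-2,2-dimethyl-1,3-dioxolane-4,5-dicarboxylate | CCOC(=O)[C@@H]1OC(C)(C)O[C@H]1C(=O)OCC | intermediate
3 | (4R,5R)-N4,N5-dimethoxy-N4,N5,2,2-tetramethyl-1,3-dioxolane-4,5-dicarboxamide | CON(C)C(=O)[C@@H]1OC(C)(C)O[C@H]1C(=O)N(C)OC | intermediate
4 | (4R,5R)-5-acetyl-N-methoxy-N,2,2-trimethyl-1,3-dioxolane-4-carboxamide | CC(=O)[C@@H]1OC(C)(C)O[C@H]1C(=O)N(C)OC | intermediate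
5 | (4R,5S)-N-methoxy-N,2,2-trimethyl-5-(prop-1-en-2-yl)-1,3-dioxolane-4-carboxamide | C=C(C)[C@@H]1OC(C)(C)O[C@H]1C(=O)N(C)OC | intermediate
6 | (4R,5S)-2,2-dimethyl-5-(prop-1-en-2-yl)-1,3-dioxolane-4-carbaldehyde (not isolated) | C=C(C)[C@@H]1OC(C)(C)O[C@H]1C=O | intermediate
7 | [(4S,5S)-2,2-dimethyl-5-(prop-1-en-2-yl)-1,3-dioxolan-4-yl]methanol | C=C(C)[C@@H]1OC(C)(C)O[C@H]1CO | intermediate
8 | [(4S,5S)-2,2-dimethyl-5-(prop-1-en-2-yl)-1,3-dioxolan-4-yl]methyl trifluoromethanesulfonate | C=C(C)[C@@H]1OC(C)(C)O[C@H]1COS(=O)(=O)C(F)(F)F | intermediate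
9 | tert-butyldimethyl(prop-2-yn-1-yloxy)silane | C#CCO[Si](C)(C)C(C)(C)C | starting material
10 | [3-(tert-butyldimethylsilyloxy)prop-1-yn-1-yl]lithium (not isolated) | [Li]C#CCO[Si](C)(C)C(C)(C)C | intermediate
11 | tert-butyl({4-[(4S,5S)-2,2-dimethyl-5-(prop-1-en-2-yl)-1,3-dioxolan-4-yl]but-2-yn-1-yl}oxy)dimethylsilane | C=C(C)[C@@H]1OC(C)(C)O[C@H]1CC#CCO[Si](C)(C)C(C)(C)C | intermediate
12 | 4-[(4S,5S)-2,2-dimethyl-5-(prop-1-en-2-yl)-1,3-dioxolan-4-yl]but-2-yn-1-ol | C=C(C)[C@@H]1OC(C)(C)O[C@H]1CC#CCO | intermediate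
13 | cyclic sodium vinylalanate: 1-oxa-2-aluminacyclopent-3-ene with two 2-methoxyethoxy groups on aluminium and the [(4S,5S)-2,2-dimethyl-5-(prop-1-en-2-yl)-1,3-dioxolan-4-yl]methyl group on C3, sodium salt (not isolated) | [Na+].COCCO[Al-]1(OCCOC)OCC=C1C[C@@H]1OC(C)(C)O[C@H]1C(C)=C | intermediate
14 | (2Z)-4-[(4S,5S)-2,2-dimethyl-5-(prop-1-en-2-yl)-1,3-dioxolan-4-yl]-3-iodobut-2-en-1-ol | C=C(C)[C@@H]1OC(C)(C)O[C@H]1C/C(I)=C/CO | intermediate
15 | (2E)-4-[(4S,5S)-2,2-dimethyl-5-(prop-1-en-2-yl)-1,3-dioxolan-4-yl]-3-methylbut-2-en-1-ol | C=C(C)[C@@H]1OC(C)(C)O[C@H]1C/C(C)=C/CO | intermediate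
16 | methyl methoxyacetate | COCC(=O)OC | starting material
17 | lithium 1,2-dimethoxyethen-1-olate (not isolated) | [Li+].COC=C([O-])OC | intermediate
18 | methyl 2-methoxy-3-oxobutanoate (racemic) | COC(C(C)=O)C(=O)OC | intermediate
19 | methyl 2-methoxy-3-{[(4-methylphenyl)sulfonyl]oxy}but-2-enoate (mixture of double-bond isomers) | COC(=O)C(OC)=C(C)OS(=O)(=O)c1ccc(C)cc1 | intermediate
20 | sodium (2E)-4-[(4S,5S)-2,2-dimethyl-5-(prop-1-en-2-yl)-1,3-dioxolan-4-yl]-3-methylbut-2-en-1-olate (not isolated) | [Na+].C=C(C)[C@@H]1OC(C)(C)O[C@H]1C/C(C)=C/C[O-] | intermediate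
21 | methyl 3-({(2E)-4-[(4S,5S)-2,2-dimethyl-5-(prop-1-en-2-yl)-1,3-dioxolan-4-yl]-3-methylbut-2-en-1-yl}oxy)-2-methoxybut-2-enoate (enoate geometry undefined) | C=C(C)[C@@H]1OC(C)(C)O[C@H]1C/C(C)=C/COC(C)=C(OC)C(=O)OC | intermediate
22 | lithium 3-({(2E)-4-[(4S,5S)-2,2-dimethyl-5-(prop-1-en-2-yl)-1,3-dioxolan-4-yl]-3-methylbut-2-en-1-yl}oxy)-1,2-dimethoxybuta-1,3-dien-1-olate (not isolated) | [Li+].C=C(C)[C@@H]1OC(C)(C)O[C@H]1C/C(C)=C/COC(=C)C(OC)=C([O-])OC | intermediate
23 | {[3-({(2E)-4-[(4S,5S)-2,2-dimethyl-5-(prop-1-en-2-yl)-1,3-dioxolan-4-yl]-3-methylbut-2-en-1-yl}oxy)-1,2-dimethoxybuta-1,3-dien-1-yl]oxy}trimethylsilane (ketene acetal geometry undefined) | C=C(C)[C@@H]1OC(C)(C)O[C@H]1C/C(C)=C/COC(=C)C(OC)=C(OC)O[Si](C)(C)C | intermediate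
24 | propargyl alcohol, prop-2-yn-1-ol | C#CCO | starting material
25 | propynal | C#CC=O | intermediate
26 | 4-({(2E)-4-[(4S,5S)-2,2-dimethyl-5-(prop-1-en-2-yl)-1,3-dioxolan-4-yl]-3-methylbut-2-en-1-yl}oxy)-5,6-dimethoxy-6-(trimethylsilyloxy)cyclohexa-1,4-diene-1-carbaldehyde (both configurations at C6, not isolated) | C=C(C)[C@@H]1OC(C)(C)O[C@H]1C/C(C)=C/COC1=C(OC)C(OC)(O[Si](C)(C)C)C(C=O)=CC1 | intermediate
27 | 4-({(2E)-4-[(4S,5S)-2,2-dimethyl-5-(prop-1-en-2-yl)-1,3-dioxolan-4-yl]-3-methylbut-2-en-1-yl}oxy)-3-methoxy-2-(trimethylsilyloxy)benzaldehyde (not isolated) | C=C(C)[C@@H]1OC(C)(C)O[C@H]1C/C(C)=C/COc1ccc(C=O)c(O[Si](C)(C)C)c1OC | intermediate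
28 | 4-({(2E)-4-[(4S,5S)-2,2-dimethyl-5-(prop-1-en-2-yl)-1,3-dioxolan-4-yl]-3-methylbut-2-en-1-yl}oxy)-2-hydroxy-3-methoxybenzaldehyde | C=C(C)[C@@H]1OC(C)(C)O[C@H]1C/C(C)=C/COc1ccc(C=O)c(O)c1OC | intermediate
29 | ketenylidenetriphenylphosphorane | O=C=C=P(c1ccccc1)(c1ccccc1)c1ccccc1 | starting material
30 | 3-({(2E)-4-[(4S,5S)-2,2-dimethyl-5-(prop-1-en-2-yl)-1,3-dioxolan-4-yl]-3-methylbut-2-en-1-yl}oxy)-6-formyl-2-methoxyphenyl (triphenylphosphoranylidene)acetate (not isolated) | C=C(C)[C@@H]1OC(C)(C)O[C@H]1C/C(C)=C/COc1ccc(C=O)c(OC(=O)C=P(c2ccccc2)(c2ccccc2)c2ccccc2)c1OC | intermediate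
31 | 7-({(2E)-4-[(4S,5S)-2,2-dimethyl-5-(prop-1-en-2-yl)-1,3-dioxolan-4-yl]-3-methylbut-2-en-1-yl}oxy)-8-methoxy-2H-chromen-2-one | C=C(C)[C@@H]1OC(C)(C)O[C@H]1C/C(C)=C/COc1ccc2ccc(=O)oc2c1OC | intermediate
32 | 7-{[(2E,5S,6S)-5,6-dihydroxy-3,7-dimethylocta-2,7-dien-1-yl]oxy}-8-methoxy-2H-chromen-2-one | C=C(C)[C@H](O)[C@@H](O)C/C(C)=C/COc1ccc2ccc(=O)oc2c1OC | target

**Count**

Total steps: 18. Longest linear sequence: 15 steps (steps 1–10, 13, 14, 16, 17, 18).

**Steps most likely to fail**

Step 13. The alkoxide may attack sulfur (tosyl transfer, which returns the keto ester enolate) or the ester carbonyl instead of the β-carbon. The fallback sets out from keto ester 18 and alcohol 15 and comes back to the route at 21. It is a Mitsunobu etherification (PPh3, DIAD, THF, 0 °C → rt) in which the roles are reversed: the enol oxygen of 18 is the acidic nucleophile and C1' of the phosphonium-activated alcohol 15 the electrophile. O-Alkylation of β-dicarbonyl enols by primary alcohols under these conditions is known, and no sulfonate is present. No new compound arises on this way (entry F0).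

Step 14. The lithium dienolate may undergo an anion-accelerated [3,3] shift of its allyl vinyl ether, or the base may metalate the allylic OCH2 group, before silylation; the diene may also hydrolyse on handling. The fallback sets out from keto ester 18 (with propynal 25 and alcohol 15) and comes back at 28; it joins the side chain only after the arene is built. Keto ester 18 with Me3SiOTf and Et3N (2.2 equiv each, Et2O, 0 °C) is silylated twice, first to methyl 2-methoxy-3-(trimethylsilyloxy)but-2-enoate F1 and then to 1,2-dimethoxy-1,3-bis(trimethylsilyloxy)buta-1,3-diene F2, which holds no allyl ether. Cycloaddition of F2 with 25 (toluene, −40 °C → rt) should give 5,6-dimethoxy-4,6-bis(trimethylsilyloxy)cyclohexa-1,4-diene-1-carbaldehyde F3, which loses methanol to 3-methoxy-2,4-bis(trimethylsilyloxy)benzaldehyde F4 and on dilute acid gives 2,4-dihydroxy-3-methoxybenzaldehyde F5. Mitsunobu etherification of F5 with 15 (PPh3, DIAD, THF, 0 °C) is expected at the 4-hydroxyl, because the 2-hydroxyl is held in the hydrogen bond to the formyl group, and gives 28.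

Step 16. The silyl ketene acetal may add to the formyl group (1,2-addition) or the ynal may oligomerise, so that the dienophile is used up before the cycloaddition. The fallback sets out from diene 23 and comes back at 28; it builds the same ring at the ester oxidation level with methyl propiolate, the best-tried dienophile for this diene class (toluene, rt → 50 °C). The adduct methyl 5,6-dimethoxy-4-(SC-oxy)-6-(trimethylsilyloxy)cyclohexa-1,4-diene-1-carboxylate F6 should lose methanol to methyl 3-methoxy-4-(SC-oxy)-2-(trimethylsilyloxy)benzoate F7, and dilute acid gives methyl 2-hydroxy-3-methoxy-4-(SC-oxy)benzoate F8. LiAlH4 (THF, 0 °C) reduces the ester to 6-(hydroxymethyl)-2-methoxy-3-(SC-oxy)phenol F9, and MnO2 (CH2Cl2, rt) oxidises the benzylic alcohol to 28.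

**Further compounds**

F0 | step 13 | none | none
F1 | step 14 | methyl 2-methoxy-3-(trimethylsilyloxy)but-2-enoate | COC(=O)C(OC)=C(C)O[Si](C)(C)C
F2 | step 14 | 1,2-dimethoxy-1,3-bis(trimethylsilyloxy)buta-1,3-diene | C=C(O[Si](C)(C)C)C(OC)=C(OC)O[Si](C)(C)C
F3 | step 14 | 5,6-dimethoxy-4,6-bis(trimethylsilyloxy)cyclohexa-1,4-diene-1-carbaldehyde | O=CC1=CCC(O[Si](C)(C)C)=C(OC)C1(OC)O[Si](C)(C)C
F4 | step 14 | 3-methoxy-2,4-bis(trimethylsilyloxy)benzaldehyde | COc1c(O[Si](C)(C)C)ccc(C=O)c1O[Si](C)(C)C
F5 | step 14 | 2,4-dihydroxy-3-methoxybenzaldehyde | COc1c(O)ccc(C=O)c1O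
F6 | step 16 | methyl 4-({(2E)-4-[(4S,5S)-2,2-dimethyl-5-(prop-1-en-2-yl)-1,3-dioxolan-4-yl]-3-methylbut-2-en-1-yl}oxy)-5,6-dimethoxy-6-(trimethylsilyloxy)cyclohexa-1,4-diene-1-carboxylate | C=C(C)[C@@H]1OC(C)(C)O[C@H]1C/C(C)=C/COC1=C(OC)C(OC)(O[Si](C)(C)C)C(C(=O)OC)=CC1
F7 | step 16 | methyl 4-({(2E)-4-[(4S,5S)-2,2-dimethyl-5-(prop-1-en-2-yl)-1,3-dioxolan-4-yl]-3-methylbut-2-en-1-yl}oxy)-3-methoxy-2-(trimethylsilyloxy)benzoate | C=C(C)[C@@H]1OC(C)(C)O[C@H]1C/C(C)=C/COc1ccc(C(=O)OC)c(O[Si](C)(C)C)c1OC
F8 | step 16 | methyl 4-({(2E)-4-[(4S,5S)-2,2-dimethyl-5-(prop-1-en-2-yl)-1,3-dioxolan-4-yl]-3-methylbut-2-en-1-yl}oxy)-2-hydroxy-3-methoxybenzoate | C=C(C)[C@@H]1OC(C)(C)O[C@H]1C/C(C)=C/COc1ccc(C(=O)OC)c(O)c1OC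
F9 | step 16 | 3-({(2E)-4-[(4S,5S)-2,2-dimethyl-5-(prop-1-en-2-yl)-1,3-dioxolan-4-yl]-3-methylbut-2-en-1-yl}oxy)-6-(hydroxymethyl)-2-methoxyphenol | C=C(C)[C@@H]1OC(C)(C)O[C@H]1C/C(C)=C/COc1ccc(CO)c(O)c1OC
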